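**Plan**

1. Rings: A = 2,4-dihydroxyphenyl, B = central benzene, C = 4-hydroxyphenyl on the exocyclic carbon, D = cyclohexadienone, E = aryl of the alkyne. Cuts: (a) both C(alpha)–C(beta) bonds of ring D, giving acetone and a 2-aroylmalonaldehyde masked as a 3-formylchromone fused to ring B; (b) exocyclic carbon–ring C (aryllithium + ketone); (c) ring B–alkyne (Sonogashira); (d) ring A–ring B (Suzuki–Miyaura).
2. Enabling feature: rings C and D exchange roles by one proton shift, so ring D can be built as a 4-hydroxyphenyl ring on a ketone carbon. In that ring the C–O carbon and its two CH neighbours are acetone; the remaining CH–C–CH unit plus the exocyclic carbon are C2, C3, CHO and C4 of a chromone.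
3. The alkyne-bearing carbon of ring B is ortho to the carbon holding the exocyclic carbon, so it can carry the chromone oxygen; that oxygen is later removed as a triflate and replaced by the alkyne.
4. Forward order: ring B from 5-bromo-2-(hydroxymethyl)phenol (ortho-lithiation/acetylation, Vilsmeier–Haack closure of the temporary pyranone ring); step 5 opens the pyranone and closes ring D from acetone, freeing the ring B oxygen; then ring A at the bromide, ring E with the alkyne at the triflate, ring C by aryllithium addition, and acid deprotection/dehydration to the quinone methide.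
5. Stereochemistry: the target has no stereocentre and its exocyclic double bond ends in a symmetric ring, so nothing has to be controlled.

Key step: step 5

Assumption: the open quinone methide drawn for the target is taken as the stable form, and the degenerate proton shift between rings C and D is taken as fast, so either ring may be written as the dienone.

Abbreviations: MOM = methoxymethyl, TBDPS = tert-butyldiphenylsilyl.

**Step 1**
Reactants: 1 5-bromo-2-(hydroxymethyl)phenol
Product: 2 [4-bromo-2-(methoxymethoxy)phenyl]methanol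
Conditions: MOMCl (1.05 equiv), K2CO3, acetone, 0 to 25 °C
Reagents that add atoms: chloromethyl methyl ether, COCCl
Why: Williamson-type O-alkylation in which K2CO3 deprotonates only the phenol, so the phenoxide should take up the MOM group (the directing group for step 3) while the benzylic alcohol stays free.

**Step 2**
Reactants: 2 [4-bromo-2-(methoxymethoxy)phenyl]methanol
Product: 3 {[4-bromo-2-(methoxymethoxy)phenyl]methoxy}(tert-butyl)diphenylsilane
Conditions: TBDPSCl, imidazole, DMF, 25 °C
Reagents that add atoms: tert-butyl(chloro)diphenylsilane, CC(C)(C)[Si](Cl)(c1ccccc1)c1ccccc1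
Why: Silyl ether formation at the only remaining hydroxyl gives a group that should survive the acidic Vilsmeier–Haack step and all later base, palladium and organolithium steps.

**Step 3**
Reactants: 3 {[4-bromo-2-(methoxymethoxy)phenyl]methoxy}(tert-butyl)diphenylsilane
Product: 6 1-[6-bromo-3-({[tert-butyl(diphenyl)silyl]oxy}methyl)-2-hydroxyphenyl]ethan-1-one, via aryllithium 4 (not isolated), via MOM ketone 5 (not isolated)
Conditions: LiN(iPr)2, THF, −78 °C; MeC(O)N(OMe)Me, −78 to 0 °C; then 1 M HCl, MeOH, 25 °C
Reagents that add atoms: N-methoxy-N-methylacetamide, CC(=O)N(C)OC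
Why: Directed ortho-metalation should take place at the only ring hydrogen ortho to the MOM ether, which lies between that oxygen and bromine and is the most acidic, the aryllithium is then acylated by the N-methoxy-N-methylamide without over-addition, and the MOM ether next to the new ketone is cleaved by the methanolic acid work-up while the silyl ether stays.

**Step 4**
Reactants: 6 1-[6-bromo-3-({[tert-butyl(diphenyl)silyl]oxy}methyl)-2-hydroxyphenyl]ethan-1-one
Product: 7 5-bromo-8-({[tert-butyl(diphenyl)silyl]oxy}methyl)-4-oxo-4H-chromene-3-carbaldehyde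
Conditions: POCl3, DMF, 0 to 45 °C; then ice-water
Reagents that add atoms: N,N-dimethylformamide, CN(C)C=O
Why: Vilsmeier–Haack double formylation of the acetyl methyl group with ring closure through the phenol oxygen is the standard route from 2-hydroxyacetophenones to 3-formylchromones and masks the ring B oxygen in a temporary pyranone ring.

**Step 5**
Reactants: 7 5-bromo-8-({[tert-butyl(diphenyl)silyl]oxy}methyl)-4-oxo-4H-chromene-3-carbaldehyde; 8 acetone
Product: 11 [6-bromo-3-({[tert-butyl(diphenyl)silyl]oxy}methyl)-2-hydroxyphenyl](4-hydroxyphenyl)methanone, via ring-opened enaminal 9 (not isolated), via aminodienone 10 (not isolated)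
Conditions: acetone (20 equiv), pyrrolidine (1.5 equiv), AcOH (1.5 equiv), EtOH, 25 °C, then 78 °C
Reagents that add atoms: none
Why: Proposed new method: pyrrolidine should add to C2 of the chromone and open the pyranone to the 2-aroyl-3-aminoacrolein 9, whose aldehyde undergoes enamine aldol condensation with acetone to the push-pull aminodienone 10; delocalisation along N–C=C–C=C–C=O lets the new enone double bond turn into the cis geometry, the second acetone carbon (as enamine or enol) attacks the aminomethylene carbon, and loss of pyrrolidine with enolisation gives the phenol. The closest known reaction types are the ring transformation of 3-formylchromones with 1,3-dicarbonyl C,C-dinucleophiles (acetonedicarboxylates, 1,3-bis(silyl enol ethers)) to 4-(2-hydroxybenzoyl)phenols, the condensation of acetone with sodium nitromalonaldehyde to 4-nitrophenol, and the benzannulation of vinamidinium salts with methyl ketones; new is the use of unactivated acetone on a formylchromone. The one ring closed is the six-membered carbocycle D, closed as a formal [3+3] by a 6-(enolendo)-exo-trig Mannich-type addition (equivalently a 6π-electrocyclisation of the aminotriene), and the aromatisation that follows makes the sequence irreversible. No stereocentre is formed. The step needs attack at the formyl carbon and at C2 instead of the ketone carbonyl, which the flanking bromine and oxygen substituents of ring B and the vinylogous-amide character of 9 should secure, and it needs one acetone per chromone, which the excess of acetone and the fast intramolecular second bond formation should secure. It delivers in one operation the hindered diaryl ketone, the para-oxygenated ring D and the free ring B oxygen that serves as the handle for the alkyne.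

**Step 6**
Reactants: 11 [6-bromo-3-({[tert-butyl(diphenyl)silyl]oxy}methyl)-2-hydroxyphenyl](4-hydroxyphenyl)methanone
Product: 12 [6-bromo-3-({[tert-butyl(diphenyl)silyl]oxy}methyl)-2-hydroxyphenyl][4-(methoxymethoxy)phenyl]methanone
Conditions: MOMCl (1.05 equiv), K2CO3, acetone, 0 °C
Reagents that add atoms: chloromethyl methyl ether, COCCl
Why: Selective Williamson-type O-alkylation, since the ring D phenol is unhindered whereas the ring B phenol is flanked by two substituents and hydrogen-bonded to the ketone, so one equivalent of reagent should protect ring D only.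

**Step 7**
Reactants: 13 4-bromobenzene-1,3-diol
Product: 14 1-bromo-2,4-bis(methoxymethoxy)benzene
Conditions: MOMCl (2.5 equiv), K2CO3, acetone, 25 to 56 °C
Reagents that add atoms: chloromethyl methyl ether, COCCl
Why: Twofold Williamson-type O-alkylation should protect both phenols of ring A as acid-labile MOM ethers.

**Step 8**
Reactants: 14 1-bromo-2,4-bis(methoxymethoxy)benzene
Product: 16 2-[2,4-bis(methoxymethoxy)phenyl]-4,4,5,5-tetramethyl-1,3,2-dioxaborolane, via aryllithium 15 (not isolated)
Conditions: n-BuLi, THF, −78 °C; then iPrOBpin, −78 to 25 °C; H2O quench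
Reagents that add atoms: 2-isopropoxy-4,4,5,5-tetramethyl-1,3,2-dioxaborolane, CC(C)OB1OC(C)(C)C(C)(C)O1
Why: Bromine–lithium exchange followed by borylation with the isopropoxy pinacol borate should give the pinacol boronate directly, which resists protodeboronation better than the free boronic acid.

**Step 9**
Reactants: 12 [6-bromo-3-({[tert-butyl(diphenyl)silyl]oxy}methyl)-2-hydroxyphenyl][4-(methoxymethoxy)phenyl]methanone; 16 2-[2,4-bis(methoxymethoxy)phenyl]-4,4,5,5-tetramethyl-1,3,2-dioxaborolane
Product: 17 [4-({[tert-butyl(diphenyl)silyl]oxy}methyl)-3-hydroxy-2',4'-bis(methoxymethoxy)biphenyl-2-yl][4-(methoxymethoxy)phenyl]methanone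
Conditions: Pd(OAc)2 (5 mol%), SPhos (10 mol%), K3PO4, toluene/H2O, 90 °C
Reagents that add atoms: none
Why: Suzuki–Miyaura coupling in which the bromide is activated by the ortho ketone, the free phenol is tolerated, and the SPhos ligand should cope with the ortho-substituted electron-rich boronate.

**Step 10**
Reactants: 17 [4-({[tert-butyl(diphenyl)silyl]oxy}methyl)-3-hydroxy-2',4'-bis(methoxymethoxy)biphenyl-2-yl][4-(methoxymethoxy)phenyl]methanone
Product: 18 4-({[tert-butyl(diphenyl)silyl]oxy}methyl)-2-[4-(methoxymethoxy)benzoyl]-2',4'-bis(methoxymethoxy)biphenyl-3-yl trifluoromethanesulfonate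
Conditions: Tf2O, pyridine, CH2Cl2, −10 to 0 °C
Reagents that add atoms: trifluoromethanesulfonic anhydride, O=S(=O)(OS(=O)(=O)C(F)(F)F)C(F)(F)F
Why: Aryl triflate formation turns the oxygen set free in step 5 into a leaving group for cross-coupling, and the MOM and silyl ethers should tolerate the cold, pyridine-buffered conditions.

**Step 11**
Reactants: 19 4-(methoxymethoxy)benzaldehyde
Product: 20 1-ethynyl-4-(methoxymethoxy)benzene
Conditions: dimethyl (1-diazo-2-oxopropyl)phosphonate, K2CO3, MeOH, 0 to 25 °C
Reagents that add atoms: dimethyl (1-diazo-2-oxopropyl)phosphonate, COP(=O)(OC)C(=[N+]=[N-])C(C)=O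
Why: Ohira–Bestmann homologation (Seyferth–Gilbert type) should convert the aldehyde into the terminal alkyne under mild base that leaves the MOM ether intact.

**Step 12**
Reactants: 18 4-({[tert-butyl(diphenyl)silyl]oxy}methyl)-2-[4-(methoxymethoxy)benzoyl]-2',4'-bis(methoxymethoxy)biphenyl-3-yl trifluoromethanesulfonate; 20 1-ethynyl-4-(methoxymethoxy)benzene
Product: 21 [4-({[tert-butyl(diphenyl)silyl]oxy}methyl)-2',4'-bis(methoxymethoxy)-3-{[4-(methoxymethoxy)phenyl]ethynyl}biphenyl-2-yl][4-(methoxymethoxy)phenyl]methanone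
Conditions: Pd(PPh3)2Cl2 (5 mol%), CuI (10 mol%), Bu4NI, Et3N, DMF, 70 °C
Reagents that add atoms: none
Why: Sonogashira coupling in which the ortho ketone activates the triflate for oxidative addition to zerovalent palladium and the iodide additive should help the hindered sulfonate to react.

**Step 13**
Reactants: 22 1-bromo-4-(methoxymethoxy)benzene; 21 [4-({[tert-butyl(diphenyl)silyl]oxy}methyl)-2',4'-bis(methoxymethoxy)-3-{[4-(methoxymethoxy)phenyl]ethynyl}biphenyl-2-yl][4-(methoxymethoxy)phenyl]methanone
Product: 24 [4-({[tert-butyl(diphenyl)silyl]oxy}methyl)-2',4'-bis(methoxymethoxy)-3-{[4-(methoxymethoxy)phenyl]ethynyl}biphenyl-2-yl]bis[4-(methoxymethoxy)phenyl]methanol, via aryllithium 23 (not isolated)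
Conditions: 22 (3 equiv), n-BuLi, THF, −78 °C; then 21, −78 to 0 °C; H2O quench
Reagents that add atoms: none
Why: Bromine–lithium exchange and 1,2-addition of the aryllithium to the non-enolisable diaryl ketone should give the triaryl carbinol, which carries two identical 4-(methoxymethoxy)phenyl groups on the carbinol carbon and so has no stereocentre.

**Step 14**
Reactants: 24 [4-({[tert-butyl(diphenyl)silyl]oxy}methyl)-2',4'-bis(methoxymethoxy)-3-{[4-(methoxymethoxy)phenyl]ethynyl}biphenyl-2-yl]bis[4-(methoxymethoxy)phenyl]methanol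
Product: 26 selaginellin F, via desilylated carbinol 25 (not isolated)
Conditions: Bu4NF, AcOH, THF, 25 °C; then 2 M HCl, MeOH/THF, 40 °C; NaHCO3 work-up
Reagents that add atoms: none
Why: Buffered fluoride desilylation, then acid hydrolysis of the five MOM acetals with ionisation of the bis(4-hydroxyphenyl) carbinol and loss of a proton from one para-hydroxyl (dehydration) should give the quinone methide, the dienone being drawn on the ring made in step 5 because rings C and D are equivalent.

**Compound list**

1 | 5-bromo-2-(hydroxymethyl)phenol | OCc1ccc(Br)cc1O | starting material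
2 | [4-bromo-2-(methoxymethoxy)phenyl]methanol | OCc1ccc(Br)cc1OCOC | intermediate
3 | {[4-bromo-2-(methoxymethoxy)phenyl]methoxy}(tert-butyl)diphenylsilane | CC(C)(C)[Si](OCc1ccc(Br)cc1OCOC)(c1ccccc1)c1ccccc1 | intermediate
4 | [6-bromo-3-({[tert-butyl(diphenyl)silyl]oxy}methyl)-2-(methoxymethoxy)phenyl]lithium | CC(C)(C)[Si](OCc1ccc(Br)c([Li])c1OCOC)(c1ccccc1)c1ccccc1 | intermediate (not isolated)
5 | 1-[6-bromo-3-({[tert-butyl(diphenyl)silyl]oxy}methyl)-2-(methoxymethoxy)phenyl]ethan-1-one | CC(C)(C)[Si](OCc1ccc(Br)c(C(C)=O)c1OCOC)(c1ccccc1)c1ccccc1 | intermediate (not isolated)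
6 | 1-[6-bromo-3-({[tert-butyl(diphenyl)silyl]oxy}methyl)-2-hydroxyphenyl]ethan-1-one | CC(C)(C)[Si](OCc1ccc(Br)c(C(C)=O)c1O)(c1ccccc1)c1ccccc1 | intermediate
7 | 5-bromo-8-({[tert-butyl(diphenyl)silyl]oxy}methyl)-4-oxo-4H-chromene-3-carbaldehyde | CC(C)(C)[Si](OCc1ccc(Br)c2c1occ(C=O)c2=O)(c1ccccc1)c1ccccc1 | intermediate
8 | acetone | CC(C)=O | starting material
9 | 2-[6-bromo-3-({[tert-butyl(diphenyl)silyl]oxy}methyl)-2-hydroxybenzoyl]-3-(pyrrolidin-1-yl)prop-2-enal (double-bond geometry mobile) | CC(C)(C)[Si](OCc1ccc(Br)c(C(=O)C(C=O)=CN2CCCC2)c1O)(c1ccccc1)c1ccccc1 | intermediate (not isolated)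
10 | 5-[6-bromo-3-({[tert-butyl(diphenyl)silyl]oxy}methyl)-2-hydroxybenzoyl]-6-(pyrrolidin-1-yl)hexa-3,5-dien-2-one (double-bond geometry mobile) | CC(C)(C)[Si](OCc1ccc(Br)c(C(=O)C(C=CC(C)=O)=CN2CCCC2)c1O)(c1ccccc1)c1ccccc1 | intermediate (not isolated)
11 | [6-bromo-3-({[tert-butyl(diphenyl)silyl]oxy}methyl)-2-hydroxyphenyl](4-hydroxyphenyl)methanone | CC(C)(C)[Si](OCc1ccc(Br)c(C(=O)c2ccc(O)cc2)c1O)(c1ccccc1)c1ccccc1 | intermediate
12 | [6-bromo-3-({[tert-butyl(diphenyl)silyl]oxy}methyl)-2-hydroxyphenyl][4-(methoxymethoxy)phenyl]methanone | CC(C)(C)[Si](OCc1ccc(Br)c(C(=O)c2ccc(OCOC)cc2)c1O)(c1ccccc1)c1ccccc1 | intermediate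
13 | 4-bromobenzene-1,3-diol | Oc1ccc(Br)c(O)c1 | starting material
14 | 1-bromo-2,4-bis(methoxymethoxy)benzene | COCOc1ccc(Br)c(OCOC)c1 | intermediate
15 | [2,4-bis(methoxymethoxy)phenyl]lithium | [Li]c1ccc(OCOC)cc1OCOC | intermediate (not isolated)
16 | 2-[2,4-bis(methoxymethoxy)phenyl]-4,4,5,5-tetramethyl-1,3,2-dioxaborolane | COCOc1ccc(B2OC(C)(C)C(C)(C)O2)c(OCOC)c1 | intermediate
17 | [4-({[tert-butyl(diphenyl)silyl]oxy}methyl)-3-hydroxy-2',4'-bis(methoxymethoxy)biphenyl-2-yl][4-(methoxymethoxy)phenyl]methanone | CC(C)(C)[Si](OCc1ccc(-c2ccc(OCOC)cc2OCOC)c(C(=O)c2ccc(OCOC)cc2)c1O)(c1ccccc1)c1ccccc1 | intermediate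
18 | 4-({[tert-butyl(diphenyl)silyl]oxy}methyl)-2-[4-(methoxymethoxy)benzoyl]-2',4'-bis(methoxymethoxy)biphenyl-3-yl trifluoromethanesulfonate | CC(C)(C)[Si](OCc1ccc(-c2ccc(OCOC)cc2OCOC)c(C(=O)c2ccc(OCOC)cc2)c1OS(=O)(=O)C(F)(F)F)(c1ccccc1)c1ccccc1 | intermediate
19 | 4-(methoxymethoxy)benzaldehyde | COCOc1ccc(C=O)cc1 | starting material
20 | 1-ethynyl-4-(methoxymethoxy)benzene | COCOc1ccc(C#C)cc1 | intermediate
21 | [4-({[tert-butyl(diphenyl)silyl]oxy}methyl)-2',4'-bis(methoxymethoxy)-3-{[4-(methoxymethoxy)phenyl]ethynyl}biphenyl-2-yl][4-(methoxymethoxy)phenyl]methanone | CC(C)(C)[Si](OCc1ccc(-c2ccc(OCOC)cc2OCOC)c(C(=O)c2ccc(OCOC)cc2)c1C#Cc1ccc(OCOC)cc1)(c1ccccc1)c1ccccc1 | intermediate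
22 | 1-bromo-4-(methoxymethoxy)benzene | COCOc1ccc(Br)cc1 | starting material
23 | [4-(methoxymethoxy)phenyl]lithium | [Li]c1ccc(OCOC)cc1 | intermediate (not isolated)
24 | [4-({[tert-butyl(diphenyl)silyl]oxy}methyl)-2',4'-bis(methoxymethoxy)-3-{[4-(methoxymethoxy)phenyl]ethynyl}biphenyl-2-yl]bis[4-(methoxymethoxy)phenyl]methanol | CC(C)(C)[Si](OCc1ccc(-c2ccc(OCOC)cc2OCOC)c(C(O)(c2ccc(OCOC)cc2)c2ccc(OCOC)cc2)c1C#Cc1ccc(OCOC)cc1)(c1ccccc1)c1ccccc1 | intermediate
25 | [4-(hydroxymethyl)-2',4'-bis(methoxymethoxy)-3-{[4-(methoxymethoxy)phenyl]ethynyl}biphenyl-2-yl]bis[4-(methoxymethoxy)phenyl]methanol | OCc1ccc(-c2ccc(OCOC)cc2OCOC)c(C(O)(c2ccc(OCOC)cc2)c2ccc(OCOC)cc2)c1C#Cc1ccc(OCOC)cc1 | intermediate (not isolated)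
26 | selaginellin F, 4-{[2',4'-dihydroxy-4-(hydroxymethyl)-3-[(4-hydroxyphenyl)ethynyl]biphenyl-2-yl](4-hydroxyphenyl)methylidene}cyclohexa-2,5-dien-1-one | O=C1C=CC(=C(c2ccc(O)cc2)c2c(-c3ccc(O)cc3O)ccc(CO)c2C#Cc2ccc(O)cc2)C=C1 | target

**Step count and risks**

Total step count: 14. Longest linear sequence: 11 steps (steps 1 to 6, 9, 10, 12, 13 and 14).

Steps most likely to fail:

1. Step 5 (Proposed new method). What may go wrong: loss of the formyl group by amine-induced retro-Claisen cleavage of the ring-opened tricarbonyl system, arrest at the trans enone without ring closure, or condensation of one acetone with two chromones. Fallback with known chemistry, in which ring D is brought in ready-made instead of being built: from 3, lithiation as in step 3 and addition to aldehyde 19 should give racemic [6-bromo-3-({[tert-butyl(diphenyl)silyl]oxy}methyl)-2-(methoxymethoxy)phenyl][4-(methoxymethoxy)phenyl]methanol F1. Oxidation with MnO2 (or Dess–Martin periodinane) should give [6-bromo-3-({[tert-butyl(diphenyl)silyl]oxy}methyl)-2-(methoxymethoxy)phenyl][4-(methoxymethoxy)phenyl]methanone F2, and HCl in MeOH should remove both MOM ethers and return to 11.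

2. Step 12. What may go wrong: slow oxidative addition and transmetalation at a triflate flanked by two ortho substituents, with S–O cleavage of the triflate back to the phenol and oxidative dimerisation of alkyne 20 as competing processes. Fallback that builds the alkyne carbon by carbon on ring B: from 18, palladium-catalysed reductive carbonylation (Pd(OAc)2, 1,3-bis(diphenylphosphino)propane, CO, Et3SiH, Et3N, DMF, 70 °C) should give 4-({[tert-butyl(diphenyl)silyl]oxy}methyl)-2-[4-(methoxymethoxy)benzoyl]-2',4'-bis(methoxymethoxy)biphenyl-3-carbaldehyde F3. Ohira–Bestmann homologation should give [4-({[tert-butyl(diphenyl)silyl]oxy}methyl)-3-ethynyl-2',4'-bis(methoxymethoxy)biphenyl-2-yl][4-(methoxymethoxy)phenyl]methanone F4, and Sonogashira coupling of this alkyne with commercial 1-iodo-4-(methoxymethoxy)benzene, an unhindered iodide, should return to 21.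

3. Step 14. What may go wrong: capture of the diarylcarbenium ion by the neighbouring ring A hydroxyl (closure to a benzo[c]chromene), acid- or fluoride-promoted addition of the benzylic hydroxyl or of water to the alkyne, and electrophilic attack of released formaldehyde equivalents on ring A. Fallback that changes the order of oxidation levels: from 24, ionic hydrogenation (Et3SiH, 3% Cl2CHCO2H in CH2Cl2, 0 °C) should trap the cation as tert-butyl{[2-{bis[4-(methoxymethoxy)phenyl]methyl}-2',4'-bis(methoxymethoxy)-3-{[4-(methoxymethoxy)phenyl]ethynyl}biphenyl-4-yl]methoxy}diphenylsilane F5 with all protecting groups in place. Bu4NF/AcOH and then HCl/MeOH should give 2'-[bis(4-hydroxyphenyl)methyl]-4'-(hydroxymethyl)-3'-[(4-hydroxyphenyl)ethynyl]biphenyl-2,4-diol F6, which cannot ionise during deprotection. Oxidation with DDQ (one equivalent, dioxane, 0 °C) by hydride abstraction from the bis(4-hydroxyphenyl)methine should return to 26.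

**Further compounds**

F1 | step 5 | [6-bromo-3-({[tert-butyl(diphenyl)silyl]oxy}methyl)-2-(methoxymethoxy)phenyl][4-(methoxymethoxy)phenyl]methanol (racemic) | CC(C)(C)[Si](OCc1ccc(Br)c(C(O)c2ccc(OCOC)cc2)c1OCOC)(c1ccccc1)c1ccccc1
F2 | step 5 | [6-bromo-3-({[tert-butyl(diphenyl)silyl]oxy}methyl)-2-(methoxymethoxy)phenyl][4-(methoxymethoxy)phenyl]methanone | CC(C)(C)[Si](OCc1ccc(Br)c(C(=O)c2ccc(OCOC)cc2)c1OCOC)(c1ccccc1)c1ccccc1
F3 | step 12 | 4-({[tert-butyl(diphenyl)silyl]oxy}methyl)-2-[4-(methoxymethoxy)benzoyl]-2',4'-bis(methoxymethoxy)biphenyl-3-carbaldehyde | CC(C)(C)[Si](OCc1ccc(-c2ccc(OCOC)cc2OCOC)c(C(=O)c2ccc(OCOC)cc2)c1C=O)(c1ccccc1)c1ccccc1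
F4 | step 12 | [4-({[tert-butyl(diphenyl)silyl]oxy}methyl)-3-ethynyl-2',4'-bis(methoxymethoxy)biphenyl-2-yl][4-(methoxymethoxy)phenyl]methanone | CC(C)(C)[Si](OCc1ccc(-c2ccc(OCOC)cc2OCOC)c(C(=O)c2ccc(OCOC)cc2)c1C#C)(c1ccccc1)c1ccccc1
F5 | step 14 | tert-butyl{[2-{bis[4-(methoxymethoxy)phenyl]methyl}-2',4'-bis(methoxymethoxy)-3-{[4-(methoxymethoxy)phenyl]ethynyl}biphenyl-4-yl]methoxy}diphenylsilane | CC(C)(C)[Si](OCc1ccc(-c2ccc(OCOC)cc2OCOC)c(C(c2ccc(OCOC)cc2)c2ccc(OCOC)cc2)c1C#Cc1ccc(OCOC)cc1)(c1ccccc1)c1ccccc1
F6 | step 14 | 2'-[bis(4-hydroxyphenyl)methyl]-4'-(hydroxymethyl)-3'-[(4-hydroxyphenyl)ethynyl]biphenyl-2,4-diol | OCc1ccc(-c2ccc(O)cc2O)c(C(c2ccc(O)cc2)c2ccc(O)cc2)c1C#Cc1ccc(O)cc1
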